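(The rate constants were drawn at random within sensible limits; what happens was integrated by code.)

Which set-up holds the largest share of what it made as target, and not as over-reaction product?

| flask | substrate | free catalyst | time | remark |
|---|---|---|---|---|
| ash | 0.50 M (fed, over 20.0 h) | 6.5 mM | 40 h | all but substrate at the start; substrate goes in evenly over 20.0 h, the run ends at 40 h |
| alder | 0.50 M | 6.5 mM |  | one stirred flow tank at steady state, fed with the mixture as stated, mean residence time 40 h |
| maple | 0.50 M | 6.5 mM | 40 h | a closed flask charged with all of it at once and left for 40 h |

    substrate + free catalyst → catalyst intermediate (k1 = 0.00177 L mol⁻¹ s⁻¹)
    catalyst intermediate → free catalyst + target (k2 = 0.00118 s⁻¹)
    target → over-reaction product (k3 = 2.47 × 10⁻⁶ s⁻¹)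

- order of the set-ups by the share of target in all that became target or over-reaction product, at the outlet or at the end, highest first (ash / alder / maple)
- share of target in all that became target or over-reaction product, at the outlet or at the end, ash
- share of target in all that became target or over-reaction product, at the outlet or at the end, alder
- share of target in all that became target or over-reaction product, at the outlet or at the end, maple

I follow one target molecule. Its chance of going on to over-reaction product is the same in every hour (a first-order loss), so its fate depends on its age, the time since it formed, and the share asked for is the average survival of all target molecules ever formed, those already lost included. The ageing number, the constant of that loss times the run or residence time, is 0.356.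

In alder the molecule stands at a fork, leaving or reacting, and its chance of leaving is one over one plus the ageing number, 73.8%. In a flask whose target formed evenly over the run, averaging the survival gives 84.1%, my even-birth mark, and alder stands lower.

Now I turn the question round: for maple to beat ash, maple's target would have to be younger on average than ash's. But maple holds [substrate] at 0.50 M from the first moment, and its half-life by the first step, with the other concentrations held at their charge, is 17 h, shorter than the run. So maple's target forms early and should fall below the mark, while ash receives its substrate over 20.0 h, half of the run, and should stand above it. I commit to ash, maple, alder, with a figure for alder alone.

The forecast gives ash > maple > alder, with 85.7% for ash, 73.8% for alder and 82.2% for maple, and says: “Slow feeding makes the target younger on average”.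

The simulation gives ash > maple > alder, with 85.8% for ash, 73.8% for alder and 82.3% for maple.

Ash stands above the even-birth mark and maple below it. A neighbouring flask is ash with 0.026 M of free catalyst, 4.00 times the charge, read at the same time, so its ageing number is still 0.356 and its mark still 84.1%. It reads 81.6%, below the mark, so by the same average its target is older than even births would make it, the opposite of ash. At its end 1.6% of the substrate remains, with target at 80.2% and over-reaction product at 18.1%.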